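The rate constants belong to no real substance; the result is computed.

Amounts first: the flasks hold the same electrophile and solid base and differ in the nucleophile charged.

| flask | electrophile | nucleophile | solid base | time |
|---|---|---|---|---|
| blue | 0.26 M | 1.80 equiv | 2.00 equiv | 40 min |
| grey | 0.26 M | 3.60 equiv | 2.00 equiv | 40 min |
| green | 0.26 M | 7.20 equiv | 2.00 equiv | 40 min |

    2 free base → homo dimer (k1 = 0.372 M⁻¹ min⁻¹)
    nucleophile + acid set free ⇌ protonated nucleophile, settled at all times (K2 = 5100 M⁻¹)
    solid base ⇌ free base, rate k3*(cs3 - [free base]) while solid is left; crystals form when [free base] > cs3 (cs3 = 0.21 M, k3 = 0.0279 min⁻¹)
    acid set free + free base ⇌ salt of the base (K4 = 7100 M⁻¹, k4 = 3.87 M⁻¹ min⁻¹)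
    electrophile + nucleophile → acid set free + product (k5 = 0.100 M⁻¹ min⁻¹)

- where a step has two of a species, its rate is k times that concentration squared, and two are used at each turn
- solid, in amounts per volume of the solution: solid base
- at the start none of the solid base is in solution
- run time (blue): 40 min

- part of the electrophile that has reacted at the end, blue
- part of the electrophile that has reacted at the end, grey
- part of the electrophile that has reacted at the end, green
- what raising the equivalents of nucleophile from its lowest to its highest value here does to the part of the electrophile that has reacted (changes below 5 percentage points count as none) (it falls / no change / it rises)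

Each turn of the product step sets one acid free, and in blue at the start the equilibrium constant of protonation times c(nucleophile) is 2400, so we let the nucleophile take that acid up and count two nucleophile for each turn.

We fold the givens into one number, the exposure E: the rate constant k of the product step times c(nucleophile) times the time, which is 1.87 for blue. It counts how many times the electrophile is divided by e if c(nucleophile) stays as charged (the pseudo-first-order view), so the part left is exp(−E).

First round, c(nucleophile) as charged:

blue: E = 1.87, reacted 84.6%
grey: E = 3.74, reacted 97.6%
green: E = 7.49, reacted 99.9%

One number is not enough: blue's first answer spends 94.0% of its nucleophile, so the charge does not stay put. We put the answer back. Taking the mean of start and end, c(nucleophile) over the run is the charge less the charged c(electrophile) times the part reacted.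

Second round, the answers we commit to:

blue: E = 0.992, reacted 62.9%
grey: E = 2.73, reacted 93.5%
green: E = 6.45, reacted 99.8%

The forecast gives 63%, 90.7% and 99.7%, with the trend "it rises", and holds that “the base barely matters”. For grey our figure is higher than its, 93.5% against 90.7%.

The flasks give 62.9% for blue, 90.6% for grey and 99.7% for green: from blue to green the part reacted goes up by 37 percentage points, so the answer on the trend is "it rises". Of the charged nucleophile, 30.4% is still free at the end in blue, 49.7% in grey and 72.3% in green. The neighbour flask is grey with 0.065 M of electrophile, the same equivalents and the same time. Its two rounds give E = 0.936, then 0.778, so 54.1% reacted, and that flask stands at 53.7%.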